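The time allowed, 25 min, is best counted in turnovers of the catalyst, since each turnover turns one substrate and one partner into one product. The flasks differ in their partner charge.

the same everywhere: substrate 0.020 M; protic impurity 10.0 mM; free catalyst 1.6 mM; time 25 min
- cedar: partner 0.0140 M
- oak: partner 0.0170 M
- alder: partner 0.0200 M

    substrate + free catalyst ⇌ catalyst intermediate A (K1 = 36 M⁻¹, k1 = 2780 M⁻¹ min⁻¹)
    partner + catalyst intermediate A → catalyst intermediate B (k2 = 2050 M⁻¹ min⁻¹)
    catalyst intermediate B ⇌ free catalyst + product (K3 = 0.017 M, k3 = 27.0 min⁻¹)
    partner ⇌ dormant form (K4 = 9.2, k4 = 0.968 min⁻¹)
    partner + protic impurity → quenched reagent (k5 = 16.1 M⁻¹ min⁻¹)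
    crystals ⇌ product, rate k6*(cs6 - [product]) while solid is left; crystals form when [product] > cs6 (cs6 = 0.64 mM, k6 = 5.99 min⁻¹)

- which of these there is most of at the end, counted by the substrate in it, cedar (catalyst intermediate B / product / catalyst intermediate A / substrate)
- which of these there is most of at the end, counted by the substrate in it, oak (catalyst intermediate B / product / catalyst intermediate A / substrate)
- which of these there is most of at the end, counted by the substrate in it, alder (catalyst intermediate B / product / catalyst intermediate A / substrate)
- amount of the one of these that there is most of at the end, in percent of the substrate charged, cedar
- amount of the one of these that there is most of at the end, in percent of the substrate charged, oak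
- amount of the one of these that there is most of at the end, in percent of the substrate charged, alder

- what is said of product includes crystals
- crystals is a solid; its amount is given per volume of the solution
- run time (cedar): 25 min

Start with the main cycle by itself: substrate binds, partner adds, product leaves. Cedar's partner, the limiting reagent at 0.0140 M against 0.020 M of substrate, pays for 8.75 turnovers of the catalyst, or 70.0% of the substrate. The reckoning treats binding and the release of product as equilibria, with substrate at 10.0 mM, half its charge, as a guess for the long part of the run. Dissolved product is held at its solubility, 0.64 mM, by the crystals. Catalyst intermediate A then stands at 0.412 mM, and the rest is free catalyst and catalyst intermediate B. Partner meets it pseudo-first-order, at 0.845 min⁻¹.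

Now add the protic impurity, held at its charge. It takes partner at 0.161 min⁻¹, less than the cycle does, so a share of 84.0% of consumed partner becomes product. Cedar's turnovers fall to 7.35.

The dormant form comes last. Partner retreats at 0.968 min⁻¹, against a consumption of 1.01 min⁻¹, so on this reckoning 49.0% of it, about half, hides in the first minutes. It returns at 0.105 min⁻¹, and each returning partner may retreat again. The drain constant is the fraction of the dormant form that leaves for good each minute, the return rate times the chance of being consumed before retreating: 0.0536 min⁻¹. After 25 min, a quarter of what hid is still hidden, which in cedar is 1.80 mM. Cedar's product comes to 51.2%, or 6.41 turnovers. About 46.7% remains as substrate, so product leads narrowly. The same factors give 62.2% for oak and 73.2% for alder, with the substrate guess a generous one for alder.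

The forecast names product for cedar, oak and alder at 59%, 68% and 75%, on the grounds that “a fast early burst of product competes with its retreat into the dormant form”; its cedar figure stands above my 51.2%.

Cedar ends with 51.7% of product against 46.1% of substrate, while oak and alder end with product at 61.2% and 69.9%. At 25.0 min, cedar still holds 0.00181 M of dormant form, worth 1.13 turnovers of partner. Left until 40 min, that store loses 0.997 mM by the drain constant, and at the share 84.0% this adds 4.19% of the substrate as product, making 55.9%. Cedar left that long reads 56.0%.

The constants used here come from no measurement; what happens was integrated by code.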